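C10 carries the angular methyl. C1 and C2 are the CH2 groups leading from it to the ether carbon C3, and C4 is the CH2 between C3 and the ring-fusion CH C5. C6 is CH2, C7 carries the hydroxyisopropyl group, and C8 and C9 are CH2. Ring A = C1–C5 and C10, ring B = C5–C10; the β face is that of the angular methyl, α the opposite one.
Retrosynthetic cuts, in order: the two silyl groups; the aryl–allyl bond para and the aryl–aryl bond ortho to the ether oxygen (traced back to Cl and Br on one arene); the C5–H bond (from a C5=C6 alkene); the ring bond C3–C4; the two methylene carbons C4 and C3–CH3 (from a ketone and an aryl ester carbonyl); the C10–C1 bond (acrylate conjugate addition).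
Enabling feature: in ring A the fully substituted ether carbon C3 (CH3, O-aryl, C2H2, C4H2) is separated from the ring-fusion methine C5 by the single methylene C4. C4 can therefore begin as the terminus of an exocyclic alkene on C5, and C3 as a cationic carbon that already holds the aryl–oxygen bond, so the hindered ether is never made by substitution.
Forward order: ring B is bought with dihydrocarvone, the C1–C3 chain is added at C10, the phenol enters as an ester, ring A closes through C3–C4, the alkene is reduced, and the biaryl and the second allyl group are attached by two cross-couplings.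
Stereochemistry: C7 from the chiral pool, C10 from an (R)-1-phenylethylamine imine, C3 from a chair transition state anchored by C10 and ring B, C5 from a radical hydrogenation that favours the trans-decalin.

Key step: step 7

Remark: 2-allyl-4-bromophenol is taken as a purchasable compound (it is the Claisen rearrangement product of allyl 4-bromophenyl ether). The target is (3R,5S,7R,10S) in the locants above: a trans-decalin with the aryloxy group axial (α) and the C3 methyl, C10 methyl and C7 side chain all β.

Step 1
Reactants: 1 (+)-dihydrocarvone, (2R,5R)-2-methyl-5-(prop-1-en-2-yl)cyclohexan-1-one (commercial material also holds the C2 epimer); 2 (R)-(+)-1-phenylethylamine; 3 methyl acrylate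
Product: 6 methyl 3-[(1S,4R)-1-methyl-2-oxo-4-(prop-1-en-2-yl)cyclohexyl]propanoate, via ketimine 4 (not isolated), via adduct imine 5 (not isolated)
Conditions: 2, TsOH (cat.), toluene, reflux, Dean–Stark; then 3, 50 °C; then 20% aq. AcOH, rt
Reagents that add atoms: water, SMILES O
Why: Asymmetric Michael addition of a chiral ketimine (d'Angelo reaction): the more substituted secondary enamine tautomer of 4 adds to the acrylate through a compact aza-ene-like transition state on the face left open by the phenyl group of the (R)-auxiliary, which places the new C10–C1 bond trans to the isopropenyl group and sets C10 as S against the modest substrate bias, a behaviour known for this imine with vinyl ketones, while the labile methyl-bearing centre of 1 is erased in the enamine.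

Step 2
Reactants: 6 methyl 3-[(1S,4R)-1-methyl-2-oxo-4-(prop-1-en-2-yl)cyclohexyl]propanoate
Product: 7 methyl 3-[(1S,4R)-4-(2-hydroxypropan-2-yl)-1-methyl-2-oxocyclohexyl]propanoate
Conditions: Co(acac)2 (20 mol %), PhSiH3, O2 (1 atm), THF, rt
Reagents that add atoms: dioxygen, SMILES O=O
Why: Mukaiyama hydration: the Co–H species formed from Co(acac)2 and PhSiH3 transfers a hydrogen atom to the terminal carbon of the 1,1-disubstituted alkene and the tertiary radical is trapped by O2 and reduced to the tertiary alcohol, conditions that leave ketone and ester alone and touch no stereocentre; the hydration is placed after step 1 so that the Michael addition runs on the small isopropenyl compound.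

Step 3
Reactants: 7 methyl 3-[(1S,4R)-4-(2-hydroxypropan-2-yl)-1-methyl-2-oxocyclohexyl]propanoate
Product: 8 methyl 3-[(1S,4R)-4-{2-[(tert-butyldimethylsilyl)oxy]propan-2-yl}-1-methyl-2-oxocyclohexyl]propanoate
Conditions: TBSOTf, 2,6-lutidine, CH2Cl2, 0 °C to rt; 0.5 M aq. citric acid wash
Reagents that add atoms: tert-butyldimethylsilyl triflate, SMILES CC(C)(C)[Si](C)(C)OS(=O)(=O)C(F)(F)F
Why: Silylation of a tertiary alcohol with a silyl triflate and a hindered pyridine base is standard, any silyl enol ether of the hindered ketone is hydrolysed in the acidic wash, and the bulky ether keeps the hydroxyl group from trapping cations in step 7.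

Step 4
Reactants: 8 methyl 3-[(1S,4R)-4-{2-[(tert-butyldimethylsilyl)oxy]propan-2-yl}-1-methyl-2-oxocyclohexyl]propanoate
Product: 10 3-[(1S,4R)-4-{2-[(tert-butyldimethylsilyl)oxy]propan-2-yl}-1-methyl-2-oxocyclohexyl]propanoic acid, via lithium carboxylate 9 (not isolated)
Conditions: LiOH, THF/MeOH/H2O, rt; then 1 M HCl to pH 4, 0 °C
Reagents that add atoms: lithium hydroxide, SMILES [Li+].[OH-]
Why: Saponification of an unhindered methyl ester by hydroxide is much faster than any condensation of the ketone enolate with the ester, and the brief mild acidification leaves the tertiary silyl ether in place.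

Step 5
Reactants: 10 3-[(1S,4R)-4-{2-[(tert-butyldimethylsilyl)oxy]propan-2-yl}-1-methyl-2-oxocyclohexyl]propanoic acid; 11 2-bromo-4-chlorophenol
Product: 12 2-bromo-4-chlorophenyl 3-[(1S,4R)-4-{2-[(tert-butyldimethylsilyl)oxy]propan-2-yl}-1-methyl-2-oxocyclohexyl]propanoate
Conditions: EDC·HCl, DMAP (20 mol %), CH2Cl2, 0 °C to rt
Reagents that add atoms: none
Why: Steglich-type carbodiimide/DMAP esterification acylates acidic phenols readily and creates the aryl–O–C3 connectivity of the target as an ordinary ester bond.

Step 6
Reactants: 12 2-bromo-4-chlorophenyl 3-[(1S,4R)-4-{2-[(tert-butyldimethylsilyl)oxy]propan-2-yl}-1-methyl-2-oxocyclohexyl]propanoate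
Product: 14 2-bromo-4-chloro-1-({4-[(1S,4R)-4-{2-[(tert-butyldimethylsilyl)oxy]propan-2-yl}-1-methyl-2-methylidenecyclohexyl]but-1-en-2-yl}oxy)benzene, via methylidene aryl ester 13 (not isolated)
Conditions: Cp2Ti(CH2)(Cl)AlMe2 (3.5 equiv, toluene), pyridine, THF, −40 °C to rt; 15% aq. NaOH at −10 °C; basic alumina
Reagents that add atoms: Cp2Ti(CH2)(Cl)AlMe2, SMILES C[Al-]1(C)C[Ti](C2C=CC=C2)(C2C=CC=C2)[Cl+]1 (cyclopentadienyl rings drawn σ-bonded)
Why: Tebbe methylenation: Cp2Ti=CH2 released by pyridine exchanges C=O for C=CH2 through oxatitanacyclobutanes, a reaction known for α-quaternary ketones and for phenyl esters (which give aryl 1-alkylvinyl ethers), and the non-basic reagent, the pyridine-bound aluminium and the basic work-up spare C7, the aryl halides, the silyl ether and the acid-labile enol ether.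

Step 7
Reactants: 14 2-bromo-4-chloro-1-({4-[(1S,4R)-4-{2-[(tert-butyldimethylsilyl)oxy]propan-2-yl}-1-methyl-2-methylidenecyclohexyl]but-1-en-2-yl}oxy)benzene
Product: 17 (3R,7R,10S)-3-(2-bromo-4-chlorophenoxy)-7-{2-[(tert-butyldimethylsilyl)oxy]propan-2-yl}-3,10-dimethyl-5(6)-octalin (alkene C5=C6; aryloxy axial on the α face), via aryloxycarbenium ion 15 (not isolated), via tertiary C5 cation 16 (not isolated)
Conditions: HNTf2 (10 mol %), CH2Cl2 (0.005 M), −78 °C; Et3N quench at −78 °C
Reagents that add atoms: none
Why: Proposed new method: HNTf2 protonates the terminal carbon of the aryl enol ether, which is far more basic than the 1,1-dialkyl alkene, so that this CH2 becomes the C3 methyl group and aryloxycarbenium ion 15 results; the terminal carbon C4 of the exocyclic methylene then bonds to C3, the charge moves to the tertiary centre C5 (16), and an axial C6 proton is passed on to the next enol ether molecule, which makes the acid catalytic. The closest known reaction types are acetal- and ketal-initiated cation–olefin cyclisations and Prins cyclisations triggered by protonation of alkyl enol ethers; what is new is a ketone-level O-aryl oxocarbenium ion whose oxygen stays outside the ring that forms. Ring A closes through a six-membered chair, 6-endo-trig with respect to the attacking C4=C5 alkene (Markovnikov) and exo with respect to the C3=O+ bond. The one new stereocentre, C3 (R), is controlled by the C10 quaternary centre and the side-chain-locked chair of ring B: C3 reaches C4 on the α face, the methyl group (larger A value) takes the equatorial site and the aryloxy group the axial α site, anti to the angular methyl and next to the developing charge at C5, an argument from conformational analysis that has not been tested. The step needs site-selective protonation (oxygen lone-pair donation), ring closure ahead of enol ether oligomerisation (high dilution, quaternary C10 in the tether), an arene that does not trap the C5 cation (deactivated by Br and Cl) and survival of the two tertiary C–O bonds (catalytic acid, −78 °C, amine quench, weakly basic aryloxy oxygen). Proton loss towards C6 should dominate because the C4–H bonds are deactivated by the adjacent C–O dipole, and any C4=C5 isomer would lead to the same C5 radical in step 8.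

Step 8
Reactants: 17 (3R,7R,10S)-3-(2-bromo-4-chlorophenoxy)-7-{2-[(tert-butyldimethylsilyl)oxy]propan-2-yl}-3,10-dimethyl-5(6)-octalin
Product: 19 (3R,5S,7R,10S)-3-(2-bromo-4-chlorophenoxy)-7-{2-[(tert-butyldimethylsilyl)oxy]propan-2-yl}-3,10-dimethyl-trans-decalin, via tertiary C5 radical 18 (not isolated)
Conditions: Mn(dpm)3 (10 mol %), PhSiH3, t-BuOOH, i-PrOH/hexane, rt, Ar
Reagents that add atoms: none
Why: Metal-hydride hydrogen-atom-transfer hydrogenation (Mukaiyama-type radical hydrogenation): the Mn–H species formed from Mn(dpm)3 and PhSiH3 gives a hydrogen atom to C6 and the tertiary radical 18 takes up the second hydrogen along the axial α direction, away from the vicinal angular methyl, so that C5 (S) is set in the more stable trans-decalin, while the aryl bromide, aryl chloride and silyl ether are left alone and the protected side chain cannot direct hydrogen to the β face.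

Step 9
Reactants: 20 2-allyl-4-bromophenol
Product: 21 (2-allyl-4-bromophenoxy)triisopropylsilane
Conditions: TIPSCl, imidazole, DMF, rt
Reagents that add atoms: triisopropylsilyl chloride, SMILES CC(C)[Si](Cl)(C(C)C)C(C)C
Why: Imidazole-promoted silylation of a phenol is routine, and the bulky aryl silyl ether flanked by the allyl group withstands organolithium and aqueous phosphate base but falls to fluoride together with the other silyl group.

Step 10
Reactants: 21 (2-allyl-4-bromophenoxy)triisopropylsilane
Product: 23 [2-allyl-4-(4,4,5,5-tetramethyl-1,3,2-dioxaborolan-2-yl)phenoxy]triisopropylsilane, via aryllithium 22 (not isolated)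
Conditions: n-BuLi, THF, −78 °C; then i-PrOBpin, −78 °C to rt
Reagents that add atoms: 2-isopropoxy-4,4,5,5-tetramethyl-1,3,2-dioxaborolane, SMILES CC(C)OB1OC(C)(C)C(C)(C)O1
Why: Bromine–lithium exchange followed by borylation with an alkoxyboronate is reliable because the exchange at −78 °C outruns deprotonation of the allylic benzylic CH2, and no transition metal is present that could move the allyl double bond.

Step 11
Reactants: 19 (3R,5S,7R,10S)-3-(2-bromo-4-chlorophenoxy)-7-{2-[(tert-butyldimethylsilyl)oxy]propan-2-yl}-3,10-dimethyl-trans-decalin; 23 [2-allyl-4-(4,4,5,5-tetramethyl-1,3,2-dioxaborolan-2-yl)phenoxy]triisopropylsilane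
Product: 24 biaryl chloride: the decalinyl ether of 19 in which Br is replaced by the 3-allyl-4-(triisopropylsilyloxy)phenyl group and Cl is retained
Conditions: Pd(dppf)Cl2 (5 mol %), K3PO4, 1,4-dioxane/H2O, 80 °C
Reagents that add atoms: none
Why: Suzuki–Miyaura coupling: zerovalent palladium carrying dppf inserts into the C–Br bond but not into the electron-rich C–Cl bond para to oxygen, and a single ortho alkoxy substituent is well tolerated.

Step 12
Reactants: 24 biaryl chloride
Product: 25 bis-silyl ether of the target: 24 with Cl replaced by allyl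
Conditions: Pd(OAc)2 (5 mol %), XPhos (10 mol %), allylBpin, K3PO4, THF/H2O, 70 °C
Reagents that add atoms: allylboronic acid pinacol ester, SMILES C=CCB1OC(C)(C)C(C)(C)O1
Why: Suzuki–Miyaura allylation of an aryl chloride: the bulky electron-rich biaryl phosphine enables oxidative addition into the unhindered C–Cl bond, the unsubstituted allyl boronate raises no regiochemical question, and fast transmetalation at moderate temperature keeps both allyl groups out of conjugation.

Step 13
Reactants: 25 bis-silyl ether of the target
Product: 27 target CNP0342687.1, (3R,5S,7R,10S)-3-{[3',5-diallyl-4'-hydroxy-(1,1'-biphenyl)-2-yl]oxy}-7-(2-hydroxypropan-2-yl)-3,10-dimethyl-trans-decalin, via monosilyl phenol 26 (not isolated)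
Conditions: TBAF (excess), THF, rt then 50 °C
Reagents that add atoms: none
Why: Fluoride-induced desilylation removes the aryl silyl ether first (26) and the hindered tertiary silyl ether on warming, and the non-acidic medium preserves the acid-labile tertiary alkyl aryl ether, the allyl groups and all four stereocentres.

Compound list
1 | (+)-dihydrocarvone, (2R,5R)-2-methyl-5-(prop-1-en-2-yl)cyclohexan-1-one | C[C@@H]1CC[C@@H](C(C)=C)CC1=O | starting material
2 | (R)-(+)-1-phenylethylamine | C[C@@H](N)c1ccccc1 | starting material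
3 | methyl acrylate | C=CC(=O)OC | starting material
4 | N-[(1R)-1-phenylethyl] ketimine of 1 (epimeric at the methyl-bearing ring carbon) | CC1CC[C@@H](C(C)=C)CC1=N[C@H](C)c1ccccc1 | intermediate
5 | methyl 3-[(1S,4R)-1-methyl-2-{[(1R)-1-phenylethyl]imino}-4-(prop-1-en-2-yl)cyclohexyl]propanoate | COC(=O)CC[C@]1(C)CC[C@@H](C(C)=C)CC1=N[C@H](C)c1ccccc1 | intermediate
6 | methyl 3-[(1S,4R)-1-methyl-2-oxo-4-(prop-1-en-2-yl)cyclohexyl]propanoate | COC(=O)CC[C@]1(C)CC[C@@H](C(C)=C)CC1=O | intermediate
7 | methyl 3-[(1S,4R)-4-(2-hydroxypropan-2-yl)-1-methyl-2-oxocyclohexyl]propanoate | COC(=O)CC[C@]1(C)CC[C@@H](C(C)(C)O)CC1=O | intermediate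
8 | tert-butyldimethylsilyl ether of 7 | COC(=O)CC[C@]1(C)CC[C@@H](C(C)(C)O[Si](C)(C)C(C)(C)C)CC1=O | intermediate
9 | lithium carboxylate of 10 | [Li+].[O-]C(=O)CC[C@]1(C)CC[C@@H](C(C)(C)O[Si](C)(C)C(C)(C)C)CC1=O | intermediate
10 | 3-[(1S,4R)-4-{2-[(tert-butyldimethylsilyl)oxy]propan-2-yl}-1-methyl-2-oxocyclohexyl]propanoic acid | OC(=O)CC[C@]1(C)CC[C@@H](C(C)(C)O[Si](C)(C)C(C)(C)C)CC1=O | intermediate
11 | 2-bromo-4-chlorophenol | Oc1ccc(Cl)cc1Br | starting material
12 | 2-bromo-4-chlorophenyl ester of 10 | O=C(Oc1ccc(Cl)cc1Br)CC[C@]1(C)CC[C@@H](C(C)(C)O[Si](C)(C)C(C)(C)C)CC1=O | intermediate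
13 | 2-bromo-4-chlorophenyl 3-[(1S,4R)-4-{2-[(tert-butyldimethylsilyl)oxy]propan-2-yl}-1-methyl-2-methylidenecyclohexyl]propanoate | O=C(Oc1ccc(Cl)cc1Br)CC[C@]1(C)CC[C@@H](C(C)(C)O[Si](C)(C)C(C)(C)C)CC1=C | intermediate
14 | aryl 1-alkylvinyl ether with exocyclic methylene (key-step precursor) | C=C(Oc1ccc(Cl)cc1Br)CC[C@]1(C)CC[C@@H](C(C)(C)O[Si](C)(C)C(C)(C)C)CC1=C | intermediate
15 | aryloxycarbenium ion at C3, as its triflimide | CC(=[O+]c1ccc(Cl)cc1Br)CC[C@]1(C)CC[C@@H](C(C)(C)O[Si](C)(C)C(C)(C)C)CC1=C.O=S(=O)([N-]S(=O)(=O)C(F)(F)F)C(F)(F)F | intermediate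
16 | bicyclic tertiary cation at C5, as its triflimide | Brc1cc(Cl)ccc1O[C@]1(C)CC[C@]2(C)CC[C@@H](C(C)(C)O[Si](C)(C)C(C)(C)C)C[C+]2C1.O=S(=O)([N-]S(=O)(=O)C(F)(F)F)C(F)(F)F | intermediate
17 | (3R,7R,10S) tertiary aryl ether 5(6)-octalin (key-step product) | Brc1cc(Cl)ccc1O[C@]1(C)CC[C@]2(C)CC[C@@H](C(C)(C)O[Si](C)(C)C(C)(C)C)C=C2C1 | intermediate
18 | tertiary C5 radical | Brc1cc(Cl)ccc1O[C@]1(C)CC[C@]2(C)CC[C@@H](C(C)(C)O[Si](C)(C)C(C)(C)C)C[C]2C1 | intermediate
19 | (3R,5S,7R,10S) tertiary aryl ether trans-decalin | Brc1cc(Cl)ccc1O[C@]1(C)CC[C@]2(C)CC[C@@H](C(C)(C)O[Si](C)(C)C(C)(C)C)C[C@H]2C1 | intermediate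
20 | 2-allyl-4-bromophenol | C=CCc1cc(Br)ccc1O | starting material
21 | (2-allyl-4-bromophenoxy)triisopropylsilane | C=CCc1cc(Br)ccc1O[Si](C(C)C)(C(C)C)C(C)C | intermediate
22 | 3-allyl-4-(triisopropylsilyloxy)phenyllithium | [Li]c1ccc(O[Si](C(C)C)(C(C)C)C(C)C)c(CC=C)c1 | intermediate
23 | [2-allyl-4-(4,4,5,5-tetramethyl-1,3,2-dioxaborolan-2-yl)phenoxy]triisopropylsilane | C=CCc1cc(B2OC(C)(C)C(C)(C)O2)ccc1O[Si](C(C)C)(C(C)C)C(C)C | intermediate
24 | biaryl chloride | Clc1ccc(O[C@]2(C)CC[C@]3(C)CC[C@@H](C(C)(C)O[Si](C)(C)C(C)(C)C)C[C@H]3C2)c(-c2ccc(O[Si](C(C)C)(C(C)C)C(C)C)c(CC=C)c2)c1 | intermediate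
25 | bis-silyl ether of the target | C=CCc1ccc(O[C@]2(C)CC[C@]3(C)CC[C@@H](C(C)(C)O[Si](C)(C)C(C)(C)C)C[C@H]3C2)c(-c2ccc(O[Si](C(C)C)(C(C)C)C(C)C)c(CC=C)c2)c1 | intermediate
26 | free phenol still carrying the tertiary silyl ether | C=CCc1ccc(O[C@]2(C)CC[C@]3(C)CC[C@@H](C(C)(C)O[Si](C)(C)C(C)(C)C)C[C@H]3C2)c(-c2ccc(O)c(CC=C)c2)c1 | intermediate
27 | CNP0342687.1 | C=CCc1ccc(O[C@]2(C)CC[C@]3(C)CC[C@@H](C(C)(C)O)C[C@H]3C2)c(-c2ccc(O)c(CC=C)c2)c1 | target

Total step count: 13. Longest linear sequence: 11 (steps 1–8 and 11–13); steps 9 and 10 form the two-step branch.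

Steps most likely to fail

Step 7.
- What may go wrong: cationic oligomerisation of the enol ether, capture of the oxocarbenium ion by traces of water, attack of the arene on the C5 cation, re-ionisation of the new tertiary C–O bond by the acid, proton loss towards C4, or weak facial discrimination at C3.
- The fallback uses known reaction types only, sets out from ketimine 4 and returns at 19. Ketimine 4 is combined with methyl vinyl ketone instead of 3 to give the vinyl ketone adduct imine F1.
- Aqueous acetic acid hydrolyses it to (2S,5R)-2-methyl-2-(3-oxobutyl)-5-(prop-1-en-2-yl)cyclohexan-1-one F2.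
- NaOMe in MeOH closes ring A by aldol condensation (Robinson annulation) to (7R,10S)-10-methyl-7-(prop-1-en-2-yl)-4-octalin-3-one F3.
- Li in NH3 with t-BuOH reduces the enone, with axial protonation at C5, to the trans-fused (5S,7R,10S)-decalin-3-one F4.
- Mukaiyama hydration as in step 2 gives the hydroxy decalone F5, and TBSOTf/2,6-lutidine gives its silyl ether F6.
- MeMgBr adds to the C3 ketone mainly along the equatorial trajectory to give the axial (3R) tertiary alcohol F7, which is separated from its epimer.
- The sodium alkoxide of F7 (NaN(SiMe3)2, toluene, rt) is O-arylated without metal catalysis by (2-bromo-4-chlorophenyl)(2,4,6-trimethoxyphenyl)iodonium tosylate F8. F8 is made in one pot from 2-bromo-4-chloro-1-iodobenzene, mCPBA, TsOH and 1,3,5-trimethoxybenzene. This ligand coupling is established for hindered tertiary alcohols and leaves the C3–O bond untouched, so 19 is reached with steps 2–8 bypassed.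

Step 8.
- What may go wrong: delivery of the second hydrogen to the β lobe of the C5 radical, because the axial aryloxy group crowds the α face, or sluggish hydrogen-atom transfer to the hindered trisubstituted alkene.
- The fallback sets out from 17 and returns at 19. It fixes C5 by a concerted syn addition instead of a radical abstraction.
- Hydroboration with BH3·SMe2 places only the small hydrogen end of the four-centre array under the aryloxy group and approaches anti to the angular methyl and the C7 side chain. Exchange with catechol then gives the 6α-(1,3,2-benzodioxaborol-2-yl)-5α-H decalin F9.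
- Its radical-chain protodeboronation with 4-tert-butylcatechol and MeOH under air turns C6 into a stereochemically irrelevant CH2 and gives 19.

Step 6.
- What may go wrong: expulsion of the rather good aryloxide leaving group from the oxatitanacycle, incomplete reaction at the hindered ketone, or premature acid-type reactions of the enol ether caused by the aluminium Lewis acid or during work-up.
- The fallback sets out from 10 and returns at 14. It separates the two methylenations.
- A Wittig reaction with excess Ph3P=CH2 (Ph3PCH3Br, KOt-Bu, THF, reflux) on the carboxylate of 10, which cannot undergo intramolecular acylation, gives 3-[(1S,4R)-4-{2-[(tert-butyldimethylsilyl)oxy]propan-2-yl}-1-methyl-2-methylidenecyclohexyl]propanoic acid F10.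
- Carbodiimide esterification with 11 as in step 5 gives 13, now isolated.
- A single Petasis methylenation with aluminium-free Cp2TiMe2 (toluene, 70 °C) converts only the ester carbonyl and gives 14.

Further compounds
F1 | step 7 | 4-[(1S,4R)-1-methyl-2-{[(1R)-1-phenylethyl]imino}-4-(prop-1-en-2-yl)cyclohexyl]butan-2-one | CC(=O)CC[C@]1(C)CC[C@@H](C(C)=C)CC1=N[C@H](C)c1ccccc1
F2 | step 7 | (2S,5R)-2-methyl-2-(3-oxobutyl)-5-(prop-1-en-2-yl)cyclohexan-1-one | CC(=O)CC[C@]1(C)CC[C@@H](C(C)=C)CC1=O
F3 | step 7 | (7R,10S)-10-methyl-7-(prop-1-en-2-yl)-4-octalin-3-one | O=C1CC[C@]2(C)CC[C@@H](C(C)=C)CC2=C1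
F4 | step 7 | (5S,7R,10S)-10-methyl-7-(prop-1-en-2-yl)-trans-decalin-3-one | O=C1CC[C@]2(C)CC[C@@H](C(C)=C)C[C@H]2C1
F5 | step 7 | (5S,7R,10S)-7-(2-hydroxypropan-2-yl)-10-methyl-trans-decalin-3-one | O=C1CC[C@]2(C)CC[C@@H](C(C)(C)O)C[C@H]2C1
F6 | step 7 | tert-butyldimethylsilyl ether of F5 | O=C1CC[C@]2(C)CC[C@@H](C(C)(C)O[Si](C)(C)C(C)(C)C)C[C@H]2C1
F7 | step 7 | (3R,5S,7R,10S)-7-{2-[(tert-butyldimethylsilyl)oxy]propan-2-yl}-3,10-dimethyl-trans-decalin-3-ol (hydroxyl axial) | O[C@]1(C)CC[C@]2(C)CC[C@@H](C(C)(C)O[Si](C)(C)C(C)(C)C)C[C@H]2C1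
F8 | step 7 | (2-bromo-4-chlorophenyl)(2,4,6-trimethoxyphenyl)iodonium 4-methylbenzenesulfonate | COc1cc(OC)c([I+]c2ccc(Cl)cc2Br)c(OC)c1.Cc1ccc(S(=O)(=O)[O-])cc1
F9 | step 8 | 6α-(1,3,2-benzodioxaborol-2-yl) derivative of 19 | Brc1cc(Cl)ccc1O[C@]1(C)CC[C@]2(C)CC[C@@H](C(C)(C)O[Si](C)(C)C(C)(C)C)[C@H](B3Oc4ccccc4O3)[C@H]2C1
F10 | step 6 | 3-[(1S,4R)-4-{2-[(tert-butyldimethylsilyl)oxy]propan-2-yl}-1-methyl-2-methylidenecyclohexyl]propanoic acid | OC(=O)CC[C@]1(C)CC[C@@H](C(C)(C)O[Si](C)(C)C(C)(C)C)CC1=C
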